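**Strategy.** The cyclohexanone ring of the tetralone (C1 carbonyl, C2, C3, C4, C4a, C8a) is read as a benzocyclobutenone (C1, C8a, C4a, C4) plus the C2–C3 unit; the route exploits that ketone C1 and quaternary C4 sit on adjacent arene carbons. (E)-3-Methylbuta-1,3-dienyllithium adds to the cyclobutenone carbonyl; the alkoxide opens conrotatorily to an o-quinodimethane and recloses by 6π electrocyclisation, which inserts C2/C3, forms C3–C4 and sets both stereocentres from alkene geometry and torquoselectivity. The 2,2-disubstituted benzocyclobutenone comes from an aryne–ketene acetal [2+2]. The racemic acid is resolved; the second phenol arises by late para-oxidation.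

Key step: step 7

Remark 1: the key step fixes only the relative configuration, so 8, 12, 13 and 17–23 are racemic. For 17–23 the SMILES show the relative configuration, drawn as the enantiomer carried on after step 9.
Remark 2: in step 9 the enantiomer of the amine that gives the less soluble salt with the (1S,2S)-acid is assigned by a test crystallisation.
Remark 3: locants — in ketone names (20, 21) the carbonyl is C1 and the quaternary carbon C4; in the names of 22–28 the quaternary carbon is C1. The overview and step 7 use the ketone numbering.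

Step 1
Reactants: 1 1-bromo-3,5-dimethoxybenzene
Product: 3 2-(4-bromo-2,6-dimethoxyphenyl)propan-2-ol, via (4-bromo-2,6-dimethoxyphenyl)lithium 2 (not isolated)
Conditions: LDA (commercial solution), THF, −78 °C; acetone, −78 → 0 °C; aq NH4Cl
Reagents that add atoms: acetone, CC(C)=O
Why: Directed ortho-metalation: the C–H between the two methoxy groups is the most acidic and best-coordinated site and LDA does not exchange the bromide, so the aryllithium adds 1,2 to acetone; no stereocentre is formed.

Step 2
Reactants: 3 2-(4-bromo-2,6-dimethoxyphenyl)propan-2-ol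
Product: 4 5-bromo-1,3-dimethoxy-2-(propan-2-yl)benzene
Conditions: Et3SiH, TFA, CH2Cl2, 0 °C → rt
Reagents that add atoms: none
Why: Ionic hydrogenation (Kursanov–Parnes): TFA ionises the tertiary benzylic alcohol to a cation stabilised by two ortho-methoxy groups and Et3SiH delivers hydride, leaving the aryl bromide untouched.

Step 3
Reactants: 5 methyl propanoate; 6 (3-bromopropoxy)(tert-butyl)dimethylsilane
Product: 8 rac-methyl 5-[(tert-butyldimethylsilyl)oxy]-2-methylpentanoate, via lithium enolate of methyl propanoate 7 (not isolated)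
Conditions: LDA, THF, −78 °C; 6, DMPU, −78 → 0 °C
Reagents that add atoms: none
Why: Ester enolate alkylation (SN2) of the kinetic lithium enolate with an unhindered primary bromide; the α-stereocentre forms racemic and is erased in step 4.

Step 4
Reactants: 8 rac-methyl 5-[(tert-butyldimethylsilyl)oxy]-2-methylpentanoate
Product: 10 ketene methyl trimethylsilyl acetal of 8 (E/Z mixture), via lithium ester enolate 9 (not isolated)
Conditions: LDA, THF, −78 °C; TMSCl, −78 °C → rt; pentane filtration, used crude
Reagents that add atoms: chlorotrimethylsilane, C[Si](C)(C)Cl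
Why: O-Silylation of the lithium ester enolate gives the tetrasubstituted ketene silyl acetal; its E/Z ratio is irrelevant because both alkene carbons lose their geometry in step 5.

Step 5
Reactants: 4 5-bromo-1,3-dimethoxy-2-(propan-2-yl)benzene; 10 ketene methyl trimethylsilyl acetal
Product: 13 rac-8-{3-[(tert-butyldimethylsilyl)oxy]propyl}-3,5-dimethoxy-8-methyl-4-(propan-2-yl)bicyclo[4.2.0]octa-1,3,5-trien-7-one, via 3,5-dimethoxy-4-(propan-2-yl)benzyne 11 (not isolated), via benzocyclobutenone methyl trimethylsilyl acetal 12 (not isolated)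
Conditions: LiTMP (from TMPH, n-BuLi), 10 (excess), THF, −78 → −20 °C; then 10% aq citric acid, THF, 0 °C
Reagents that add atoms: none
Why: Aryne [2+2] cycloaddition with a ketene silyl acetal: LiTMP removes the proton between Br and OMe (both ortho positions of symmetric 4 are equivalent), LiBr loss gives the aryne, the nucleophilic acetal β-carbon attacks the aryne carbon remote from the flanking methoxy group and the aryl anion next to OMe closes on the oxocarbenium carbon, so after mild hydrolysis the carbonyl sits next to OMe; the quaternary centre forms as a racemate.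

Step 6
Reactants: 14 2-methylprop-2-enal (methacrolein)
Product: 15 (1E)-1-iodo-3-methylbuta-1,3-diene
Conditions: CrCl2, CHI3, THF, 0 °C, dark; pentane extraction, used as solution
Reagents that add atoms: iodoform, IC(I)I
Why: Takai–Utimoto olefination: the gem-dichromium species from CHI3/CrCl2 adds to the aldehyde and anti-elimination gives the (E)-vinyl iodide.

Step 7
Reactants: 13 rac-benzocyclobutenone; 15 (1E)-1-iodo-3-methylbuta-1,3-diene
Product: 20 rac-(3S,4S)-4-{3-[(tert-butyldimethylsilyl)oxy]propyl}-6,8-dimethoxy-4-methyl-7-(propan-2-yl)-3-(prop-1-en-2-yl)-3,4-dihydronaphthalen-1(2H)-one, via (E)-3-methylbuta-1,3-dienyllithium 16 (not isolated), via lithium benzocyclobutenolate 17 (not isolated), via o-quinodimethane alkoxide 18 (not isolated), via lithium enolate 19 (not isolated)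
Conditions: 15, t-BuLi (2 equiv per 15), Et2O, −78 °C; 13 in THF, −78 → 0 °C; aq NH4Cl
Reagents that add atoms: none
Why: I/Li exchange with retention gives (E)-dienyllithium 16, which adds to the strained, non-enolisable carbonyl of 13 on the face anti to the silyloxypropyl arm (syn to the smaller methyl), giving alkoxide 17 with O⁻ cis to the arm. Alkoxide-accelerated conrotatory 4π opening then turns O⁻ outward (Li held by the neighbouring OMe), which places the dienyl group and the arm inward and the methyl outward in o-quinodimethane 18. Disrotatory thermal 6π electrocyclisation of the C4=C4a–C8a=C1–C2=C3 triene closes the six-membered ketone ring by forming C3–C4 with rearomatisation, so the four-membered ring C1–C8a–C4a–C4 has taken up C2 and C3; protonation of enolate 19 at C2 gives 20. The closest known reaction type is the ring expansion of 1-alkenylbenzocyclobutenols and their alkoxides to dihydronaphthalenones by 4π opening/6π closure. C4 is controlled by torquoselectivity (the cis relation of O⁻ and arm in 17) and C3 by the E geometry of the alkene, so the two outward groups, 4-methyl and 3-isopropenyl, end cis as the target requires; the absolute configuration is not controlled here (racemate, resolved in step 9). The step needs facial selectivity in the carbonyl addition, secured by the size difference between CH3 and the CH2CH2CH2OTBS arm with its non-coordinating silyl ether, and 6π closure faster than [1,5]-H shift, favoured by low temperature and the aromatisation driving force; the E alkene rules out 8π closure through the isopropenyl group.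

Step 8
Reactants: 20 rac-silyl ether ketone
Product: 23 rac-3-[(1S,2S)-5,7-dimethoxy-1-methyl-4-oxo-6-(propan-2-yl)-2-(prop-1-en-2-yl)-1,2,3,4-tetrahydronaphthalen-1-yl]propanoic acid, via primary alcohol 21 (not isolated), via aldehyde 22 (not isolated)
Conditions: Jones reagent (CrO3, aq H2SO4), acetone, 0 °C
Reagents that add atoms: water, O
Why: Jones oxidation: the acidic chromic acid medium cleaves the primary TBS ether in situ and oxidises the alcohol through the aldehyde hydrate to the acid, while the 1,1-disubstituted alkene, the aryl ketone and the methyl ethers should survive short exposure at 0 °C; no stereocentre is touched.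

Step 9
Reactants: 23 rac-acid
Product: 25 3-[(1S,2S)-5,7-dimethoxy-1-methyl-4-oxo-6-(propan-2-yl)-2-(prop-1-en-2-yl)-1,2,3,4-tetrahydronaphthalen-1-yl]propanoic acid, via 1-phenylethylammonium salt 24 (not isolated)
Conditions: 1-phenylethylamine (0.55 equiv; the enantiomer found to precipitate the (1S,2S)-acid), EtOAc/EtOH, crystallise to constant rotation; salt partitioned between 1 M HCl and EtOAc
Reagents that add atoms: none
Why: Classical resolution by diastereomeric salt crystallisation fixes the absolute configuration of both centres, which are not epimerisable and so are not scrambled afterwards.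

Step 10
Reactants: 25 (1S,2S)-dimethoxy acid
Product: 26 3-[(1S,2S)-5-hydroxy-7-methoxy-1-methyl-4-oxo-6-(propan-2-yl)-2-(prop-1-en-2-yl)-1,2,3,4-tetrahydronaphthalen-1-yl]propanoic acid
Conditions: BCl3, CH2Cl2, −78 → −20 °C; aq NaHCO3, then pH 3
Reagents that add atoms: none
Why: Chelation-controlled Lewis acid demethylation: BCl3 bridges the ketone oxygen and the peri methoxy oxygen in a six-membered chelate, so only this methyl leaves as MeCl and the non-chelating 7-methoxy group stays.

Step 11
Reactants: 26 (1S,2S)-phenol acid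
Product: 28 3-[(1S,2S)-5,8-dihydroxy-7-methoxy-1-methyl-4-oxo-6-(propan-2-yl)-2-(prop-1-en-2-yl)-1,2,3,4-tetrahydronaphthalen-1-yl]propanoic acid (target), via 5,8-quinone 27 (not isolated)
Conditions: Fremy's salt, KH2PO4 buffer, acetone/H2O, 0 °C → rt; then aq Na2S2O4, EtOAc, argon; pH 3
Reagents that add atoms: potassium nitrosodisulfonate (Fremy's salt), [K+].[K+].[O]N(S(=O)(=O)[O-])S(=O)(=O)[O-]
Why: Teuber oxidation: Fremy's radical oxidises the phenol at its only free ring position (para to OH) to the p-quinone, the new oxygen coming from the nitroxyl, and dithionite reduces the quinone to the hydroquinone; the stereocentres are remote and untouched.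

**Compound list**

1 | 1-bromo-3,5-dimethoxybenzene | COc1cc(Br)cc(OC)c1 | starting material
2 | (4-bromo-2,6-dimethoxyphenyl)lithium | COc1cc(Br)cc(OC)c1[Li] | intermediate (not isolated)
3 | 2-(4-bromo-2,6-dimethoxyphenyl)propan-2-ol | COc1cc(Br)cc(OC)c1C(C)(C)O | intermediate
4 | 5-bromo-1,3-dimethoxy-2-(propan-2-yl)benzene | COc1cc(Br)cc(OC)c1C(C)C | intermediate
5 | methyl propanoate | CCC(=O)OC | starting material
6 | (3-bromopropoxy)(tert-butyl)dimethylsilane | BrCCCO[Si](C)(C)C(C)(C)C | starting material
7 | lithium enolate of methyl propanoate (geometry not relevant) | CC=C(OC)O[Li] | intermediate (not isolated)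
8 | rac-methyl 5-[(tert-butyldimethylsilyl)oxy]-2-methylpentanoate | COC(=O)C(C)CCCO[Si](C)(C)C(C)(C)C | intermediate
9 | lithium enolate of 8 | COC(O[Li])=C(C)CCCO[Si](C)(C)C(C)(C)C | intermediate (not isolated)
10 | tert-butyl({5-methoxy-4-methyl-5-[(trimethylsilyl)oxy]pent-4-en-1-yl}oxy)dimethylsilane (ketene silyl acetal, E/Z mixture) | COC(O[Si](C)(C)C)=C(C)CCCO[Si](C)(C)C(C)(C)C | intermediate
11 | 3,5-dimethoxy-4-(propan-2-yl)benzyne | COC1=CC#CC(OC)=C1C(C)C | intermediate (not isolated)
12 | 8-{3-[(tert-butyldimethylsilyl)oxy]propyl}-3,5,7-trimethoxy-8-methyl-4-(propan-2-yl)-7-[(trimethylsilyl)oxy]bicyclo[4.2.0]octa-1,3,5-triene (diastereomer mixture, racemic) | COC1(O[Si](C)(C)C)c2c(OC)c(C(C)C)c(OC)cc2C1(C)CCCO[Si](C)(C)C(C)(C)C | intermediate (not isolated)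
13 | rac-8-{3-[(tert-butyldimethylsilyl)oxy]propyl}-3,5-dimethoxy-8-methyl-4-(propan-2-yl)bicyclo[4.2.0]octa-1,3,5-trien-7-one | O=C1c2c(OC)c(C(C)C)c(OC)cc2C1(C)CCCO[Si](C)(C)C(C)(C)C | intermediate
14 | 2-methylprop-2-enal (methacrolein) | CC(=C)C=O | starting material
15 | (1E)-1-iodo-3-methylbuta-1,3-diene | C=C(C)/C=C/I | intermediate
16 | [(1E)-3-methylbuta-1,3-dien-1-yl]lithium | C=C(C)/C=C/[Li] | intermediate (not isolated)
17 | lithium rac-(7R,8R)-8-{3-[(tert-butyldimethylsilyl)oxy]propyl}-3,5-dimethoxy-8-methyl-7-[(1E)-3-methylbuta-1,3-dien-1-yl]-4-(propan-2-yl)bicyclo[4.2.0]octa-1,3,5-trien-7-olate (O cis to the silyloxypropyl arm) | [Li]O[C@@]1(/C=C/C(C)=C)c2c(OC)c(C(C)C)c(OC)cc2[C@@]1(C)CCCO[Si](C)(C)C(C)(C)C | intermediate (not isolated)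
18 | o-quinodimethane lithium alkoxide (exocyclic C=C(OLi)(dienyl): O outward, dienyl inward; exocyclic C=C(CH3)(arm): methyl outward, arm inward) | [Li]O/C(/C=C/C(C)=C)=C1\C(OC)=C(C(C)C)C(OC)=C/C1=C(\C)/CCCO[Si](C)(C)C(C)(C)C | intermediate (not isolated)
19 | lithium enolate of 20 | C=C(C)[C@@H]1C=C(O[Li])c2c(OC)c(C(C)C)c(OC)cc2[C@@]1(C)CCCO[Si](C)(C)C(C)(C)C | intermediate (not isolated)
20 | rac-(3S,4S)-4-{3-[(tert-butyldimethylsilyl)oxy]propyl}-6,8-dimethoxy-4-methyl-7-(propan-2-yl)-3-(prop-1-en-2-yl)-3,4-dihydronaphthalen-1(2H)-one | C=C(C)[C@@H]1CC(=O)c2c(OC)c(C(C)C)c(OC)cc2[C@@]1(C)CCCO[Si](C)(C)C(C)(C)C | intermediate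
21 | rac-(3S,4S)-4-(3-hydroxypropyl)-6,8-dimethoxy-4-methyl-7-(propan-2-yl)-3-(prop-1-en-2-yl)-3,4-dihydronaphthalen-1(2H)-one | C=C(C)[C@@H]1CC(=O)c2c(OC)c(C(C)C)c(OC)cc2[C@@]1(C)CCCO | intermediate (not isolated)
22 | rac-3-[(1S,2S)-5,7-dimethoxy-1-methyl-4-oxo-6-(propan-2-yl)-2-(prop-1-en-2-yl)-1,2,3,4-tetrahydronaphthalen-1-yl]propanal | C=C(C)[C@@H]1CC(=O)c2c(OC)c(C(C)C)c(OC)cc2[C@@]1(C)CCC=O | intermediate (not isolated)
23 | rac-3-[(1S,2S)-5,7-dimethoxy-1-methyl-4-oxo-6-(propan-2-yl)-2-(prop-1-en-2-yl)-1,2,3,4-tetrahydronaphthalen-1-yl]propanoic acid | C=C(C)[C@@H]1CC(=O)c2c(OC)c(C(C)C)c(OC)cc2[C@@]1(C)CCC(=O)O | intermediate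
24 | 1-phenylethylammonium salt of 25 (one enantiomer of the amine, drawn without its configuration) | CC([NH3+])c1ccccc1.C=C(C)[C@@H]1CC(=O)c2c(OC)c(C(C)C)c(OC)cc2[C@@]1(C)CCC(=O)[O-] | intermediate (not isolated)
25 | 3-[(1S,2S)-5,7-dimethoxy-1-methyl-4-oxo-6-(propan-2-yl)-2-(prop-1-en-2-yl)-1,2,3,4-tetrahydronaphthalen-1-yl]propanoic acid (single enantiomer) | C=C(C)[C@@H]1CC(=O)c2c(OC)c(C(C)C)c(OC)cc2[C@@]1(C)CCC(=O)O | intermediate
26 | 3-[(1S,2S)-5-hydroxy-7-methoxy-1-methyl-4-oxo-6-(propan-2-yl)-2-(prop-1-en-2-yl)-1,2,3,4-tetrahydronaphthalen-1-yl]propanoic acid | C=C(C)[C@@H]1CC(=O)c2c(O)c(C(C)C)c(OC)cc2[C@@]1(C)CCC(=O)O | intermediate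
27 | 3-[(1S,2S)-7-methoxy-1-methyl-4,5,8-trioxo-6-(propan-2-yl)-2-(prop-1-en-2-yl)-1,2,3,4,5,8-hexahydronaphthalen-1-yl]propanoic acid | C=C(C)[C@@H]1CC(=O)C2=C(C(=O)C(OC)=C(C(C)C)C2=O)[C@@]1(C)CCC(=O)O | intermediate (not isolated)
28 | 3-[(1S,2S)-5,8-dihydroxy-7-methoxy-1-methyl-4-oxo-6-(propan-2-yl)-2-(prop-1-en-2-yl)-1,2,3,4-tetrahydronaphthalen-1-yl]propanoic acid | C=C(C)[C@@H]1CC(=O)c2c(O)c(C(C)C)c(OC)c(O)c2[C@@]1(C)CCC(=O)O | target

**Step count.** Total: 11 steps. Longest linear sequence: 8 steps (1, 2, 5, 7, 8, 9, 10, 11).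

**Steps most likely to fail**

Step 7. The carbonyl addition may discriminate poorly between the methyl and the silyloxypropyl face; the epimeric alkoxide is then carried by the same electrocyclic sequence to the C4 epimer. The anionic o-quinodimethane may also leak through a [1,5]-hydrogen shift. Fallback, setting out from 13 and 15: the addition is run as above but quenched at −78 °C with AcOH/THF, so the carbinols are isolated. The wanted isomer, rac-(7R,8R)-8-{3-[(tert-butyldimethylsilyl)oxy]propyl}-3,5-dimethoxy-8-methyl-7-[(1E)-3-methylbuta-1,3-dien-1-yl]-4-(propan-2-yl)bicyclo[4.2.0]octa-1,3,5-trien-7-ol F1, is separated by chromatography and silylated (TMS-imidazole) to its trimethylsilyl ether F2. Heating F2 in toluene (about 90 °C) opens the ring through the neutral siloxy-o-quinodimethane (OSiMe3 outward) and closes it to the trimethylsilyl enol ether of 20 F3. K2CO3/MeOH then gives 20, where the route is rejoined.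

Step 5. The aryne may be consumed by the amide base or by ene and proton-transfer pathways faster than the hindered tetrasubstituted acetal adds, or the aryl anion may be protonated before ring closure. Fallback, setting out from 4 and 8: Pd-catalysed ester α-arylation (Pd(dba)2, P(t-Bu)3, LiNCy2, toluene) builds the quaternary centre as rac-methyl 5-[(tert-butyldimethylsilyl)oxy]-2-[3,5-dimethoxy-4-(propan-2-yl)phenyl]-2-methylpentanoate F4. NBS in MeCN brominates one of the two equivalent positions ortho to the quaternary carbon to give rac-methyl 2-[2-bromo-3,5-dimethoxy-4-(propan-2-yl)phenyl]-5-[(tert-butyldimethylsilyl)oxy]-2-methylpentanoate F5. Br/Li exchange (t-BuLi, THF, −100 °C) and 4-exo acyl substitution on the ester (Parham cyclisation) return the route at 13.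

Step 11. One-electron oxidation of the hydrogen-bonded, acyl-deactivated phenol may be slow, and the quinone/hydroquinone pair may degrade. Fallback, setting out from 25: the oxygen is introduced by two-electron chemistry before demethylation. NBS (MeCN, −20 °C) brominates the only free ring position to give 3-[(1S,2S)-8-bromo-5,7-dimethoxy-1-methyl-4-oxo-6-(propan-2-yl)-2-(prop-1-en-2-yl)-1,2,3,4-tetrahydronaphthalen-1-yl]propanoic acid F6. Pd-catalysed hydroxylation (Pd2(dba)3, t-BuXPhos, KOH, dioxane/H2O) gives 3-[(1S,2S)-8-hydroxy-5,7-dimethoxy-1-methyl-4-oxo-6-(propan-2-yl)-2-(prop-1-en-2-yl)-1,2,3,4-tetrahydronaphthalen-1-yl]propanoic acid F7. BCl3 as in step 10 removes only the methyl peri to the ketone and gives 28 directly.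

**Further compounds**

F1 | step 7 | rac-(7R,8R)-8-{3-[(tert-butyldimethylsilyl)oxy]propyl}-3,5-dimethoxy-8-methyl-7-[(1E)-3-methylbuta-1,3-dien-1-yl]-4-(propan-2-yl)bicyclo[4.2.0]octa-1,3,5-trien-7-ol | O[C@@]1(/C=C/C(C)=C)c2c(OC)c(C(C)C)c(OC)cc2[C@@]1(C)CCCO[Si](C)(C)C(C)(C)C
F2 | step 7 | trimethylsilyl ether of F1 | C[Si](C)(C)O[C@@]1(/C=C/C(C)=C)c2c(OC)c(C(C)C)c(OC)cc2[C@@]1(C)CCCO[Si](C)(C)C(C)(C)C
F3 | step 7 | trimethylsilyl enol ether of 20 | C=C(C)[C@@H]1C=C(O[Si](C)(C)C)c2c(OC)c(C(C)C)c(OC)cc2[C@@]1(C)CCCO[Si](C)(C)C(C)(C)C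
F4 | step 5 | rac-methyl 5-[(tert-butyldimethylsilyl)oxy]-2-[3,5-dimethoxy-4-(propan-2-yl)phenyl]-2-methylpentanoate | COC(=O)C(C)(CCCO[Si](C)(C)C(C)(C)C)c1cc(OC)c(C(C)C)c(OC)c1
F5 | step 5 | rac-methyl 2-[2-bromo-3,5-dimethoxy-4-(propan-2-yl)phenyl]-5-[(tert-butyldimethylsilyl)oxy]-2-methylpentanoate | COC(=O)C(C)(CCCO[Si](C)(C)C(C)(C)C)c1cc(OC)c(C(C)C)c(OC)c1Br
F6 | step 11 | 3-[(1S,2S)-8-bromo-5,7-dimethoxy-1-methyl-4-oxo-6-(propan-2-yl)-2-(prop-1-en-2-yl)-1,2,3,4-tetrahydronaphthalen-1-yl]propanoic acid | C=C(C)[C@@H]1CC(=O)c2c(OC)c(C(C)C)c(OC)c(Br)c2[C@@]1(C)CCC(=O)O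
F7 | step 11 | 3-[(1S,2S)-8-hydroxy-5,7-dimethoxy-1-methyl-4-oxo-6-(propan-2-yl)-2-(prop-1-en-2-yl)-1,2,3,4-tetrahydronaphthalen-1-yl]propanoic acid | C=C(C)[C@@H]1CC(=O)c2c(OC)c(C(C)C)c(OC)c(O)c2[C@@]1(C)CCC(=O)O
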